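**Retrosynthetic overview**
1. The target comes from its tetrabenzyl ether by a final BCl3 debenzylation. Target numbering is used for all intermediates: O1, C2 (CO2Me), C3 (ring B), C4 (=CH–ring C), C5 (=O). Ring A is the lactone.
2. Ring A comes from ring expansion of an α-benzylidene-β-lactone (O1–C3–C4–C5) that carries ring B and CO2Me on the exocyclic C2. O1 and ring B change places between C3 and C2. The new O1–C2 bond closes ring A, and the temporary O1–C3 bond, absent from the target, is cleaved.
3. Enabling feature: ring B stands next to the C–O bond, and its para oxygen (on C4 of ring B) lets C1 of ring B bridge C2 and C3 as a phenonium ion. Oxetanone strain drives the shift. The C3–O1 bond lies in the nodal plane of the C4=CH–ring C π system, so the styrene stays a spectator.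
4. The β-lactone comes from a β-hydroxy acid, and that from an alkenyl bromide in which CO replaces the Br cis to ring C (Z alkene). The bromide comes from an Evans syn aldol of an arylacetyl oxazolidinone (C2, ring B) with a (Z)-α-bromoenal (C3, C4, ring C), which sets both stereocentres.
5. Order of ring formation: the temporary oxetanone first, ring A second.

Key step: step 8

Assumption: the SMILES is read as the 2,3-cis lactone (2S,3R) with a Z exocyclic alkene (ring C cis to the C5 carbonyl).

Step 1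
Reactants: 1 3,4-bis(benzyloxy)benzaldehyde; 2 (triphenylphosphoranylidene)acetaldehyde
Product: 4 (2Z)-3-[3,4-bis(benzyloxy)phenyl]-2-bromoprop-2-enal, via bromo ylide 3 (not isolated)
Conditions: 2, NBS, ClCH2CH2Cl, 0 °C; then 1, 80 °C
Reagents that add atoms: N-bromosuccinimide, O=C1CCC(=O)N1Br
Why: Bromination of the stabilised ylide followed by a Wittig olefination should place ring C trans to the formyl group, as stabilised ylides do, giving the Z-bromoenal in which Br (the later C5 carboxyl) is cis to ring C.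

Step 2
Reactants: 5 [3,4-bis(benzyloxy)phenyl]acetic acid; 6 (4R)-4-benzyl-1,3-oxazolidin-2-one
Product: 7 (4R)-4-benzyl-3-{[3,4-bis(benzyloxy)phenyl]acetyl}-1,3-oxazolidin-2-one
Conditions: DCC, DMAP (cat.), CH2Cl2, 0 °C to rt
Reagents that add atoms: none
Why: Steglich-type carbodiimide N-acylation of the oxazolidinone with an unhindered arylacetic acid touches no stereocentre.

Step 3
Reactants: 7 (4R)-4-benzyl-3-{[3,4-bis(benzyloxy)phenyl]acetyl}-1,3-oxazolidin-2-one; 4 (2Z)-3-[3,4-bis(benzyloxy)phenyl]-2-bromoprop-2-enal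
Product: 9 (4R)-4-benzyl-3-{(2R,3R,4Z)-2,5-bis[3,4-bis(benzyloxy)phenyl]-4-bromo-3-hydroxypent-4-enoyl}-1,3-oxazolidin-2-one, via dibutylboron Z-enolate 8 (not isolated)
Conditions: Bu2BOTf, Et3N, CH2Cl2, −78 to 0 °C; 4, −78 to 0 °C; then H2O2, MeOH, pH 7 buffer, 0 °C
Reagents that add atoms: none
Why: In this Evans syn aldol addition the Z-boron enolate adds 1,2 to the enal through a Zimmerman–Traxler chair on the face away from the benzyl group of the (R)-auxiliary, which should set (2R,3R), that is C2 (still bearing ring B) and C3 (still bearing oxygen).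

Step 4
Reactants: 9 the aldol imide
Product: 11 (2R,3R,4Z)-2,5-bis[3,4-bis(benzyloxy)phenyl]-4-bromo-3-hydroxypent-4-enoic acid, via peroxy acid 10 (not isolated)
Conditions: LiOH, H2O2, THF/H2O, 0 °C; then Na2SO3; 1 M HCl
Reagents that add atoms: hydrogen peroxide, OO
Why: Hydroperoxide attacks the exocyclic imide carbonyl selectively (standard auxiliary cleavage) and sulfite reduces the peracid, so at 0 °C the α-aryl centre and the alkenyl bromide should stay untouched.

Step 5
Reactants: 11 the hydroxy acid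
Product: 12 methyl (2R,3R,4Z)-2,5-bis[3,4-bis(benzyloxy)phenyl]-4-bromo-3-hydroxypent-4-enoate
Conditions: TMSCHN2, PhMe/MeOH, 0 °C
Reagents that add atoms: (trimethylsilyl)diazomethane, C[Si](C)(C)C=[N+]=[N-]
Why: O-Methylation of the acid by the diazoalkane is neutral, so the aldol unit is exposed neither to retro-aldol cleavage nor to epimerisation.

Step 6
Reactants: 12 the bromo hydroxy ester
Product: 13 (2Z,3R,4R)-2-[3,4-bis(benzyloxy)benzylidene]-4-[3,4-bis(benzyloxy)phenyl]-3-hydroxy-5-methoxy-5-oxopentanoic acid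
Conditions: Pd(OAc)2 (cat.), PPh3 (cat.), CO (3 bar), H2O, Et3N, DMF, 60 °C
Reagents that add atoms: carbon monoxide, [C-]#[O+]; water, O
Why: In this palladium-catalysed hydroxycarbonylation of an alkenyl bromide, oxidative addition, CO insertion and hydrolysis of the acylpalladium all retain the alkene geometry, so the carboxyl group takes the place of Br cis to ring C (Z).

Step 7
Reactants: 13 the β-hydroxy acid
Product: 15 methyl (2R)-2-[3,4-bis(benzyloxy)phenyl]-2-{(2R,3Z)-3-[3,4-bis(benzyloxy)benzylidene]-4-oxooxetan-2-yl}acetate, via mixed sulfonic anhydride 14 (not isolated)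
Conditions: PhSO2Cl, pyridine, 0 °C
Reagents that add atoms: none
Why: Carboxyl activation followed by 4-exo-trig attack of the C3 hydroxyl is the standard β-lactonisation of β-hydroxy and α-methylene-β-hydroxy acids, and because it forms the acyl–O bond it retains the C3–O bond and both stereocentres.

Step 8
Reactants: 15 the α-benzylidene-β-lactone
Product: 17 methyl (2S,3R,4Z)-4-[3,4-bis(benzyloxy)benzylidene]-3-[3,4-bis(benzyloxy)phenyl]-5-oxooxolane-2-carboxylate, via phenonium carboxylate 16 (not isolated)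
Conditions: Zn(OTf)2, 4 Å MS, CH2Cl2, −20 °C to rt
Reagents that add atoms: none
Why: Proposed new method: zinc coordination weakens the C3–O1 bond of the strained oxetanone, ring B on C2 attacks C3 from the rear (O1–C3–C2–C1 of ring B antiperiplanar) to give the spiro[2.5]octadienyl (phenonium) ion 16 with its charge on the para oxygen of ring B, and the released carboxylate opens the three-membered ring at C2; the closest known reaction type is the Lewis-acid-promoted dyotropic (Wagner–Meerwein) ring expansion of β-lactones to γ-butyrolactones with a 1,2-shift of hydride, alkyl, acyl or aryl, and what is new is an oxygen terminus α to an ester and an α-alkylidene lactone. Ring A closes 5-exo-tet (the breaking C2–C1(ring B) bond lies outside the forming ring), whereas return to C3 only regenerates the four-membered ring, so relief of oxetanone strain makes ring A the sink. C3 is set by inversion (ring B enters anti to O1) and C2 by inversion (O1 enters anti to ring B), so the syn R,R array of 15 becomes the cis (2S,3R) array that an equilibrating closure would not give. The step needs ring B to migrate rather than H or CO2Me, which its two alkoxy groups secure because only the electron-rich arene gives anchimeric assistance. It also needs the benzylidene unit to stay out of the ionisation: the C3–O1 bond lies in the plane of the oxetanone and of C4=CH, the nodal plane of that π system, so no allyl cation can form at the moment of cleavage, attack at C2 needs only a small rotation about C3–C4, and the Z geometry and the C3 configuration should be kept.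

Step 9
Reactants: 17 the tetrabenzyl ether
Product: 18 methyl (2S,3R,4Z)-4-(3,4-dihydroxybenzylidene)-3-(3,4-dihydroxyphenyl)-5-oxooxolane-2-carboxylate
Conditions: BCl3, C6HMe5, CH2Cl2, −78 °C; then MeOH/CHCl3, aqueous work-up
Reagents that add atoms: none
Why: Lewis-acid debenzylation with pentamethylbenzene as a non-basic Friedel–Crafts trap for benzyl cations is neither reductive nor basic, so the alkene, the methyl ester, the lactone and the epimerisable cis C2 centre should survive.

**Compound list**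
1 | 3,4-bis(benzyloxy)benzaldehyde | O=Cc1ccc(OCc2ccccc2)c(OCc2ccccc2)c1 | starting material
2 | (triphenylphosphoranylidene)acetaldehyde | O=CC=P(c1ccccc1)(c1ccccc1)c1ccccc1 | starting material
3 | 2-bromo-2-(triphenylphosphoranylidene)acetaldehyde (bromo ylide) | O=CC(Br)=P(c1ccccc1)(c1ccccc1)c1ccccc1 | intermediate
4 | (2Z)-3-[3,4-bis(benzyloxy)phenyl]-2-bromoprop-2-enal | O=C/C(Br)=C/c1ccc(OCc2ccccc2)c(OCc2ccccc2)c1 | intermediate
5 | [3,4-bis(benzyloxy)phenyl]acetic acid | OC(=O)Cc1ccc(OCc2ccccc2)c(OCc2ccccc2)c1 | starting material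
6 | (4R)-4-benzyl-1,3-oxazolidin-2-one | O=C1OC[C@@H](Cc2ccccc2)N1 | starting material
7 | (4R)-4-benzyl-3-{[3,4-bis(benzyloxy)phenyl]acetyl}-1,3-oxazolidin-2-one | O=C1OC[C@@H](Cc2ccccc2)N1C(=O)Cc1ccc(OCc2ccccc2)c(OCc2ccccc2)c1 | intermediate
8 | dibutylboron (Z)-enolate of 7 | CCCCB(CCCC)O/C(=C\c1ccc(OCc2ccccc2)c(OCc2ccccc2)c1)N1C(=O)OC[C@H]1Cc1ccccc1 | intermediate
9 | (4R)-4-benzyl-3-{(2R,3R,4Z)-2,5-bis[3,4-bis(benzyloxy)phenyl]-4-bromo-3-hydroxypent-4-enoyl}-1,3-oxazolidin-2-one | O=C1OC[C@@H](Cc2ccccc2)N1C(=O)[C@H](c1ccc(OCc2ccccc2)c(OCc2ccccc2)c1)[C@@H](O)/C(Br)=C/c1ccc(OCc2ccccc2)c(OCc2ccccc2)c1 | intermediate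
10 | (2R,3R,4Z)-2,5-bis[3,4-bis(benzyloxy)phenyl]-4-bromo-3-hydroxypent-4-eneperoxoic acid | OOC(=O)[C@H](c1ccc(OCc2ccccc2)c(OCc2ccccc2)c1)[C@@H](O)/C(Br)=C/c1ccc(OCc2ccccc2)c(OCc2ccccc2)c1 | intermediate
11 | (2R,3R,4Z)-2,5-bis[3,4-bis(benzyloxy)phenyl]-4-bromo-3-hydroxypent-4-enoic acid | OC(=O)[C@H](c1ccc(OCc2ccccc2)c(OCc2ccccc2)c1)[C@@H](O)/C(Br)=C/c1ccc(OCc2ccccc2)c(OCc2ccccc2)c1 | intermediate
12 | methyl (2R,3R,4Z)-2,5-bis[3,4-bis(benzyloxy)phenyl]-4-bromo-3-hydroxypent-4-enoate | COC(=O)[C@H](c1ccc(OCc2ccccc2)c(OCc2ccccc2)c1)[C@@H](O)/C(Br)=C/c1ccc(OCc2ccccc2)c(OCc2ccccc2)c1 | intermediate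
13 | (2Z,3R,4R)-2-[3,4-bis(benzyloxy)benzylidene]-4-[3,4-bis(benzyloxy)phenyl]-3-hydroxy-5-methoxy-5-oxopentanoic acid | COC(=O)[C@H](c1ccc(OCc2ccccc2)c(OCc2ccccc2)c1)[C@@H](O)/C(C(=O)O)=C/c1ccc(OCc2ccccc2)c(OCc2ccccc2)c1 | intermediate
14 | mixed carboxylic benzenesulfonic anhydride of 13 | COC(=O)[C@H](c1ccc(OCc2ccccc2)c(OCc2ccccc2)c1)[C@@H](O)/C(C(=O)OS(=O)(=O)c1ccccc1)=C/c1ccc(OCc2ccccc2)c(OCc2ccccc2)c1 | intermediate
15 | methyl (2R)-2-[3,4-bis(benzyloxy)phenyl]-2-{(2R,3Z)-3-[3,4-bis(benzyloxy)benzylidene]-4-oxooxetan-2-yl}acetate | COC(=O)[C@H](c1ccc(OCc2ccccc2)c(OCc2ccccc2)c1)[C@H]1OC(=O)/C1=C\c1ccc(OCc2ccccc2)c(OCc2ccccc2)c1 | intermediate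
16 | phenonium carboxylate: C1 of ring B bridges C2 and C3 as a spiro[2.5]octadienyl cation, alkenyl and CO2Me cis on the three-membered ring, drawn without zinc | [O-]C(=O)/C(=C\c1ccc(OCc2ccccc2)c(OCc2ccccc2)c1)[C@@H]1[C@H](C(=O)OC)C12C=CC(=[O+]Cc3ccccc3)C(OCc3ccccc3)=C2 | intermediate
17 | methyl (2S,3R,4Z)-4-[3,4-bis(benzyloxy)benzylidene]-3-[3,4-bis(benzyloxy)phenyl]-5-oxooxolane-2-carboxylate | COC(=O)[C@H]1OC(=O)/C(=C\c2ccc(OCc3ccccc3)c(OCc3ccccc3)c2)[C@H]1c1ccc(OCc2ccccc2)c(OCc2ccccc2)c1 | intermediate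
18 | methyl (2S,3R,4Z)-4-(3,4-dihydroxybenzylidene)-3-(3,4-dihydroxyphenyl)-5-oxooxolane-2-carboxylate | COC(=O)[C@H]1OC(=O)/C(=C\c2ccc(O)c(O)c2)[C@H]1c1ccc(O)c(O)c1 | target

Total step count: 9. Longest linear sequence: 8 (steps 1, 3, 4, 5, 6, 7, 8, 9).

**Steps most likely to fail**

**Step 8.** The bridged ion may lose the acidic C2 proton to give a dienoic acid. It may also open to the ring C-stabilised allyl cation before O1 reaches C2, which would erode the C3 configuration, the cis relationship and the Z geometry.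
- The fallback uses known chemistry, sets out from 4 and comes back at 17.
- Horner–Wadsworth–Emmons olefination of 4 with trimethyl phosphonoacetate (LiCl, iPr2NEt, MeCN) would give methyl (2E,4Z)-5-[3,4-bis(benzyloxy)phenyl]-4-bromopenta-2,4-dienoate F1.
- Hayashi–Miyaura 1,4-addition of 3,4-bis(benzyloxy)phenylboronic acid would follow, using [RhCl(C2H4)2]2 and a chiral bicyclo[2.2.2]octadiene ligand whose enantiomer is chosen for 3R. It would place ring B directly on C3 and give methyl (3R,4Z)-3,5-bis[3,4-bis(benzyloxy)phenyl]-4-bromopent-4-enoate F2.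
- Davis enolate hydroxylation (KN(SiMe3)2, 2-(phenylsulfonyl)-3-phenyloxaziridine, THF, −78 °C) and separation of the epimers would give methyl (2R,3S,4Z)-3,5-bis[3,4-bis(benzyloxy)phenyl]-4-bromo-2-hydroxypent-4-enoate F3.
- Hydroxycarbonylation as in step 6 would give (2Z,3R,4R)-2-[3,4-bis(benzyloxy)benzylidene]-3-[3,4-bis(benzyloxy)phenyl]-4-hydroxy-5-methoxy-5-oxopentanoic acid F4.
- Mitsunobu lactonisation (PPh3, DIAD, PhMe, 0 °C) would close O1–C2 by SN2 inversion at the activated α-hydroxy ester and deliver 17.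

**Step 7.** The C3 hydroxyl may be sulfonylated instead of the carboxyl group, followed by elimination toward the α-aryl ester.
- The fallback sets out from 12 and comes back at 15.
- It is a palladium-catalysed carbonylative ring closure of the 2-bromoallylic alcohol (Pd(PPh3)4, CO, iPr2NEt, MeCN, 50 °C).
- The acylpalladium is captured by the neighbouring hydroxyl, so the free acid and any sulfonylating agent are avoided.
- New compounds: none F0.

**Step 4.** Retro-aldol cleavage or epimerisation of the α-aryl centre may occur under basic peroxide.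
- The fallback sets out from 5 and 4 and comes back at 12.
- Compound 5 would be esterified (TMSCHN2) to methyl [3,4-bis(benzyloxy)phenyl]acetate F5.
- F5 would be enolised with diisopinocampheylboron triflate and iPr2NEt and added to 4. This is a reagent-controlled syn boron aldol of an arylacetate ester, with the enantiomer of the reagent chosen for 2R,3R.
- It gives 12 directly and bypasses the auxiliary and every basic cleavage.

**Further compounds**
F1 | step 8 | methyl (2E,4Z)-5-[3,4-bis(benzyloxy)phenyl]-4-bromopenta-2,4-dienoate | COC(=O)/C=C/C(Br)=C/c1ccc(OCc2ccccc2)c(OCc2ccccc2)c1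
F2 | step 8 | methyl (3R,4Z)-3,5-bis[3,4-bis(benzyloxy)phenyl]-4-bromopent-4-enoate | COC(=O)C[C@H](c1ccc(OCc2ccccc2)c(OCc2ccccc2)c1)/C(Br)=C/c1ccc(OCc2ccccc2)c(OCc2ccccc2)c1
F3 | step 8 | methyl (2R,3S,4Z)-3,5-bis[3,4-bis(benzyloxy)phenyl]-4-bromo-2-hydroxypent-4-enoate | COC(=O)[C@H](O)[C@H](c1ccc(OCc2ccccc2)c(OCc2ccccc2)c1)/C(Br)=C/c1ccc(OCc2ccccc2)c(OCc2ccccc2)c1
F4 | step 8 | (2Z,3R,4R)-2-[3,4-bis(benzyloxy)benzylidene]-3-[3,4-bis(benzyloxy)phenyl]-4-hydroxy-5-methoxy-5-oxopentanoic acid | COC(=O)[C@H](O)[C@H](c1ccc(OCc2ccccc2)c(OCc2ccccc2)c1)/C(C(=O)O)=C/c1ccc(OCc2ccccc2)c(OCc2ccccc2)c1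
F0 | step 7 | none | none
F5 | step 4 | methyl [3,4-bis(benzyloxy)phenyl]acetate | COC(=O)Cc1ccc(OCc2ccccc2)c(OCc2ccccc2)c1
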